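**Plan**

Cuts: the quinone methide at C7 is traced back to a tetra-O-methyl triarylcarbinol. The carbinol is cut at a C7–aryl bond to a 2-alkynylbenzophenone plus an aryllithium, and ring A, taken one oxidation level down to a cyclohexa-1,3-diene, is opened at C1–C6 and C3=C4.
Enabling feature: ring A (C1 methyl, C2 H, C3 H, C4 aryl, C5 bearing C7, C6 bearing the alkyne C8≡C9) is the sum of a crotyl unit C1(CH3)–C2–C3 and a C4–C5–C6 unit. Because C4 and C7 both carry a 4-oxygenated phenyl group, that unit is a symmetrical diaroylmethane (C4, C5, C7) alkylidenated at C5 by an arylpropynal (C6, C8, C9).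
Forward order: ynal and diketone are condensed (C5=C6), and the crotyl ylide then closes ring A, the only ring made in the route (the four outer six-membered rings are bought). DDQ aromatises ring A, the last aryl group is added at C7, and BBr3 frees the phenols and the quinone methide.
Stereochemistry: the target has no stereocentre and no stereogenic double bond. The two sp3 centres (C5, C6) that arise in the annulation vanish on aromatisation.

Key step: step 4

Remark: technical crotyl bromide carries some Z isomer and 3-bromobut-1-ene; both end in the same delocalised ylide, so the E descriptor of 6 and 8 has no bearing on the outcome.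

**Step 1**
Reactants: 1 4-ethynylanisole
Product: 3 3-(4-methoxyphenyl)prop-2-ynal, via lithium (4-methoxyphenyl)acetylide 2 (not isolated)
Conditions: n-BuLi, THF, −78 °C; DMF, −78 °C → rt; reverse quench into 10% aq KH2PO4/MTBE, 0 °C
Reagents that add atoms: N,N-dimethylformamide, CN(C)C=O
Why: Deprotonation of the terminal alkyne and Bouveault-type formylation of the acetylide with DMF is the standard entry to arylpropynals, and the buffered reverse quench collapses the hemiaminal alkoxide before the released dimethylamine can add to the ynal.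

**Step 2**
Reactants: 3 3-(4-methoxyphenyl)prop-2-ynal; 4 1,3-bis(4-methoxyphenyl)propane-1,3-dione
Product: 5 1,3-bis(4-methoxyphenyl)-2-[3-(4-methoxyphenyl)prop-2-yn-1-ylidene]propane-1,3-dione
Conditions: piperidine (20 mol %), AcOH (20 mol %), 4 Å MS, toluene, 0 °C → rt
Reagents that add atoms: none
Why: Knoevenagel condensation of the unhindered, strongly electrophilic ynal (through its iminium ion) with the enolisable diaroylmethane follows the protocol used for the well-known 2-(alk-2-ynylidene)-1,3-diketones, and the identity of the two aroyl groups means that no alkene geometry arises.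

**Step 3**
Reactants: 6 crotyl bromide [(E)-1-bromobut-2-ene]; 7 triphenylphosphine
Product: 8 (E)-but-2-en-1-yl(triphenyl)phosphonium bromide
Conditions: toluene, 80 °C; the precipitated salt is filtered off and dried
Reagents that add atoms: none
Why: SN2 quaternisation of PPh3 by a primary allylic bromide is fast and is driven by precipitation of the salt from toluene.

**Step 4**
Reactants: 5 1,3-bis(4-methoxyphenyl)-2-[3-(4-methoxyphenyl)prop-2-yn-1-ylidene]propane-1,3-dione; 8 (E)-but-2-en-1-yl(triphenyl)phosphonium bromide
Product: 12 (4-methoxyphenyl)[2-(4-methoxyphenyl)-6-[(4-methoxyphenyl)ethynyl]-5-methylcyclohexa-2,4-dien-1-yl]methanone (racemic cis/trans mixture), via crotyl ylide 9 (not isolated), via vinylphosphonium enolate 10 (not isolated), via ring-closing allylic ylide 11 (not isolated)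
Conditions: 8 (1.2 equiv), KOt-Bu (1.15 equiv), THF, 0 °C; then 5, −78 °C → rt, then 60 °C
Reagents that add atoms: none
Why: KOt-Bu turns 8 into the delocalised allylic ylide 9, whose methyl-bearing γ-carbon (C1) adds to the alkylidene carbon C6 of 5 to give the vinylphosphonium diketone enolate 10; a proton shift from C1 to C5, relayed by the t-BuOH formed in the deprotonation, gives the new allylic ylide 11, whose carbon C3 attacks one aroyl carbonyl (C4) and expels Ph3PO. The closest known reaction type is the [3+3] cyclohexadiene annulation of allylidenephosphoranes with enones and alkylidene β-dicarbonyl compounds (conjugate addition, then intramolecular Wittig olefination). Ring A closes by 6-exo-trig attack of C3 on the C4 carbonyl and collapse of the oxaphosphetane, which needs the Z arrangement about C1=C2 that the delocalised ylide can reach by rotation or by reversible reprotonation to 10. C5 and C6 become stereocentres without control (C5 is epimerisable, so the trans isomer should prevail), which does not matter because step 5 removes both. The step needs γ-1,4-addition rather than α-attack, addition at the alkyne terminus C9 or direct olefination: C6 is an unhindered CH made strongly electrophilic by two aroyl groups, C9 is shielded and deactivated by its anisyl group, the cross-conjugated aryl ketones react only slowly with a semistabilised ylide from outside, the PPh3 group crowds the α-carbon, and conjugate additions that release the stabilised diketone enolate are reversible, so only the γ-adduct drains away through the irreversible six-membered olefination. Since the two aroyl groups are identical, either one can be olefinated and the other remains as the C7 ketone.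

**Step 5**
Reactants: 12 (4-methoxyphenyl)[2-(4-methoxyphenyl)-6-[(4-methoxyphenyl)ethynyl]-5-methylcyclohexa-2,4-dien-1-yl]methanone
Product: 13 (4-methoxyphenyl){4'-methoxy-3-[(4-methoxyphenyl)ethynyl]-4-methylbiphenyl-2-yl}methanone
Conditions: DDQ (1.2 equiv), toluene, rt
Reagents that add atoms: none
Why: In this DDQ dehydrogenation, hydride abstraction from the allylic and propargylic C6–H gives an arenium-type cation that loses the acidic C5–H, so cis and trans isomers and any double-bond isomers of 12 should converge on one arene while anisyl ethers, alkyne and ketone are untouched at room temperature.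

**Step 6**
Reactants: 13 (4-methoxyphenyl){4'-methoxy-3-[(4-methoxyphenyl)ethynyl]-4-methylbiphenyl-2-yl}methanone; 14 4-bromoanisole
Product: 16 bis(4-methoxyphenyl){4'-methoxy-3-[(4-methoxyphenyl)ethynyl]-4-methylbiphenyl-2-yl}methanol, via 4-methoxyphenyllithium 15 (not isolated)
Conditions: 14 (3 equiv), n-BuLi (3 equiv), THF, −78 °C; then 13, −78 → 0 °C; H2O quench
Reagents that add atoms: none
Why: Bromine–lithium exchange followed by 1,2-addition of the aryllithium to a non-enolisable diaryl ketone is well established for 2-alkynylbenzophenones, the slim alkyne flank leaves the carbonyl accessible, and the low temperature and non-acidic quench keep the alkoxide off the alkyne and the acid-labile carbinol intact.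

**Step 7**
Reactants: 16 bis(4-methoxyphenyl){4'-methoxy-3-[(4-methoxyphenyl)ethynyl]-4-methylbiphenyl-2-yl}methanol
Product: 18 selaginellin U, via tetrahydroxy triarylcarbenium bromide 17 (not isolated)
Conditions: BBr3 (10 equiv), CH2Cl2, −78 °C → rt; then ice–water, EtOAc extraction
Reagents that add atoms: none
Why: BBr3 cleavage of the four aryl methyl ethers goes along with ionisation of the carbinol to a trityl-type cation stabilised by two para oxygen substituents, which on aqueous work-up loses a phenolic proton to give the p-quinone methide (fuchsone formation).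

**Compound list**

| No. | Name | SMILES | Role |
|---|---|---|---|
| 1 | 4-ethynylanisole | C#Cc1ccc(OC)cc1 | starting material |
| 2 | lithium (4-methoxyphenyl)acetylide | [Li]C#Cc1ccc(OC)cc1 | intermediate |
| 3 | 3-(4-methoxyphenyl)prop-2-ynal | O=CC#Cc1ccc(OC)cc1 | intermediate |
| 4 | 1,3-bis(4-methoxyphenyl)propane-1,3-dione | COc1ccc(C(=O)CC(=O)c2ccc(OC)cc2)cc1 | starting material |
| 5 | 1,3-bis(4-methoxyphenyl)-2-[3-(4-methoxyphenyl)prop-2-yn-1-ylidene]propane-1,3-dione | COc1ccc(cc1)C(=O)C(=CC#Cc1ccc(OC)cc1)C(=O)c1ccc(OC)cc1 | intermediate |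
| 6 | crotyl bromide, (E)-1-bromobut-2-ene | C/C=C/CBr | starting material |
| 7 | triphenylphosphine | c1ccc(cc1)P(c1ccccc1)c1ccccc1 | starting material |
| 8 | (E)-but-2-en-1-yl(triphenyl)phosphonium bromide | C/C=C/C[P+](c1ccccc1)(c1ccccc1)c1ccccc1.[Br-] | intermediate |
| 9 | (E)-but-2-en-1-ylidene(triphenyl)-λ5-phosphane (crotyl ylide) | C/C=C/C=P(c1ccccc1)(c1ccccc1)c1ccccc1 | intermediate |
| 10 | triphenyl[(1E)-4-[bis(4-methoxybenzoyl)methanidyl]-6-(4-methoxyphenyl)-3-methylhex-1-en-5-yn-1-yl]phosphonium inner salt (drawn as the enolate; diastereomer mixture) | CC(/C=C/[P+](c1ccccc1)(c1ccccc1)c1ccccc1)C(C#Cc1ccc(OC)cc1)C(C(=O)c1ccc(OC)cc1)=C([O-])c1ccc(OC)cc1 | intermediate |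
| 11 | 1,3-bis(4-methoxyphenyl)-2-[1-(4-methoxyphenyl)-4-methyl-6-(triphenyl-λ5-phosphanylidene)hex-4-en-1-yn-3-yl]propane-1,3-dione (racemic, mobile alkene geometry) | CC(=CC=P(c1ccccc1)(c1ccccc1)c1ccccc1)C(C#Cc1ccc(OC)cc1)C(C(=O)c1ccc(OC)cc1)C(=O)c1ccc(OC)cc1 | intermediate |
| 12 | (4-methoxyphenyl)[2-(4-methoxyphenyl)-6-[(4-methoxyphenyl)ethynyl]-5-methylcyclohexa-2,4-dien-1-yl]methanone (racemic cis/trans mixture) | CC1=CC=C(c2ccc(OC)cc2)C(C(=O)c2ccc(OC)cc2)C1C#Cc1ccc(OC)cc1 | intermediate |
| 13 | (4-methoxyphenyl){4'-methoxy-3-[(4-methoxyphenyl)ethynyl]-4-methylbiphenyl-2-yl}methanone | Cc1ccc(-c2ccc(OC)cc2)c(C(=O)c2ccc(OC)cc2)c1C#Cc1ccc(OC)cc1 | intermediate |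
| 14 | 4-bromoanisole | COc1ccc(Br)cc1 | starting material |
| 15 | 4-methoxyphenyllithium | [Li]c1ccc(OC)cc1 | intermediate |
| 16 | bis(4-methoxyphenyl){4'-methoxy-3-[(4-methoxyphenyl)ethynyl]-4-methylbiphenyl-2-yl}methanol | Cc1ccc(-c2ccc(OC)cc2)c(C(O)(c2ccc(OC)cc2)c2ccc(OC)cc2)c1C#Cc1ccc(OC)cc1 | intermediate |
| 17 | bis(4-hydroxyphenyl){4'-hydroxy-3-[(4-hydroxyphenyl)ethynyl]-4-methylbiphenyl-2-yl}methylium bromide | Cc1ccc(-c2ccc(O)cc2)c([C+](c2ccc(O)cc2)c2ccc(O)cc2)c1C#Cc1ccc(O)cc1.[Br-] | intermediate |
| 18 | selaginellin U, 4-[(4-hydroxyphenyl){4'-hydroxy-3-[(4-hydroxyphenyl)ethynyl]-4-methylbiphenyl-2-yl}methylidene]cyclohexa-2,5-dien-1-one | Cc1ccc(-c2ccc(O)cc2)c(C(=C2C=CC(=O)C=C2)c2ccc(O)cc2)c1C#Cc1ccc(O)cc1 | target |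

**Step count**

Total step count: 7.
Longest linear sequence: 6 (steps 1, 2, 4, 5, 6, 7). Step 3 is a one-step side branch.

**Steps most likely to fail**

1. **Step 4 (annulation).**
   - What may go wrong: bond formation may occur through the α-carbon of the ylide, leading on to cyclopropanation with loss of PPh3 or to plain olefination of a ketone. Conjugate addition at the alkyne terminus may be followed by cyclisation of a carbonyl oxygen onto the resulting allene. The reaction may also stall at the stabilised enolate because the proton shift to the reactive ylide lags behind decomposition.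
   - Fallback, setting out from 3 and 8 and rejoining at 13: ring A is assembled by a [4+2] union of the same two branch compounds. Claisen–Schmidt condensation of ynal 3 with 4'-methoxyacetophenone (cat. NaOH, EtOH, 0 °C) should give (E)-1,5-bis(4-methoxyphenyl)pent-2-en-4-yn-1-one F1. Wittig olefination of 4-methoxybenzaldehyde with the ylide from salt 8 (KOt-Bu, THF), followed by iodine-catalysed equilibration, should give 1-methoxy-4-[(1E,3E)-penta-1,3-dien-1-yl]benzene F2. A thermal (toluene, 130 °C, sealed tube) or Me2AlCl-promoted Diels–Alder reaction follows. In it the anisyl-bearing diene terminus pairs with the aroyl-bearing alkene carbon (ortho rule, the aryl group outweighing methyl as director). This should give (4-methoxyphenyl)[2-(4-methoxyphenyl)-6-[(4-methoxyphenyl)ethynyl]-5-methylcyclohex-3-en-1-yl]methanone F3. DDQ (2.5 equiv, 1,4-dioxane, 100 °C) should dehydrogenate F3 to benzophenone 13.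

2. **Step 2 (Knoevenagel condensation).**
   - What may go wrong: a second diketone molecule may add in Michael fashion to the very electrophilic product, the amine may induce oligomerisation of the ynal, or the bulky diaroylmethane may condense sluggishly.
   - Fallback, setting out from 4 and 1 and rejoining at 5: carbon C6 is first placed on the diketone and the alkyne is attached afterwards. Diketone 4 and N,N-dimethylformamide dimethyl acetal (toluene, 110 °C) should give 2-[(dimethylamino)methylidene]-1,3-bis(4-methoxyphenyl)propane-1,3-dione F4. Alkyne 1 and EtMgBr (THF, 40 °C) should give bromo[(4-methoxyphenyl)ethynyl]magnesium F5. A Benary reaction of F4 with F5 (1,4-addition to the vinylogous amide, loss of dimethylamine on dilute HCl work-up) should deliver 5.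

3. **Step 7 (global demethylation and dehydration).**
   - What may go wrong: the long-lived carbenium ion may be attacked by the neighbouring alkyne or the C4 aryl ring as the ether oxygens are tied up by boron. HBr may add across the electron-rich alkyne, or ether cleavage may be incomplete.
   - Fallback, setting out from 16 and rejoining at 18: the cation is removed before the Lewis acid step and the oxidation level is restored afterwards. Ionic hydrogenation of 16 (Et3SiH, a few equivalents of TFA, CH2Cl2, 0 °C) should give the triarylmethane 2-[bis(4-methoxyphenyl)methyl]-4'-methoxy-3-[(4-methoxyphenyl)ethynyl]-4-methylbiphenyl F6. BBr3 (CH2Cl2, −78 °C → rt) should give the tetraphenol 4,4'-({4'-hydroxy-3-[(4-hydroxyphenyl)ethynyl]-4-methylbiphenyl-2-yl}methanediyl)diphenol F7. Oxidation of this leuco form with DDQ (1 equiv, THF, rt), the classical route from bis(4-hydroxyphenyl)arylmethanes to fuchsones, should give 18.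

**Further compounds**

F1 | step 4 | (E)-1,5-bis(4-methoxyphenyl)pent-2-en-4-yn-1-one | COc1ccc(cc1)C(=O)/C=C/C#Cc1ccc(OC)cc1
F2 | step 4 | 1-methoxy-4-[(1E,3E)-penta-1,3-dien-1-yl]benzene | C/C=C/C=C/c1ccc(OC)cc1
F3 | step 4 | (4-methoxyphenyl)[2-(4-methoxyphenyl)-6-[(4-methoxyphenyl)ethynyl]-5-methylcyclohex-3-en-1-yl]methanone (racemic endo/exo mixture) | CC1C=CC(c2ccc(OC)cc2)C(C(=O)c2ccc(OC)cc2)C1C#Cc1ccc(OC)cc1
F4 | step 2 | 2-[(dimethylamino)methylidene]-1,3-bis(4-methoxyphenyl)propane-1,3-dione | CN(C)C=C(C(=O)c1ccc(OC)cc1)C(=O)c1ccc(OC)cc1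
F5 | step 2 | bromo[(4-methoxyphenyl)ethynyl]magnesium | COc1ccc(cc1)C#C[Mg]Br
F6 | step 7 | 2-[bis(4-methoxyphenyl)methyl]-4'-methoxy-3-[(4-methoxyphenyl)ethynyl]-4-methylbiphenyl | Cc1ccc(-c2ccc(OC)cc2)c(C(c2ccc(OC)cc2)c2ccc(OC)cc2)c1C#Cc1ccc(OC)cc1
F7 | step 7 | 4,4'-({4'-hydroxy-3-[(4-hydroxyphenyl)ethynyl]-4-methylbiphenyl-2-yl}methanediyl)diphenol | Cc1ccc(-c2ccc(O)cc2)c(C(c2ccc(O)cc2)c2ccc(O)cc2)c1C#Cc1ccc(O)cc1
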